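**Plan**

Retrosynthesis: the two acetates and the C11=C13 methylene come off first. The lactone is cut at O8–C12 and C7–C11 (a butenolide from a glyoxylate aldol condensation). The ten-membered ring is then folded back by re-joining C6 and C10, which turns the C6 ketone and the E C1=C10 alkene into a C6 alkoxide and a C1 mesylate.
Enabling feature: the oxygenated C6 and the methyl-bearing C10 face each other across the ring. A C6–C10 bond therefore gives a five-membered ring (C6–C10) fused to a seven-membered ring (C10, C1–C6) that holds the cis C4/C5 unit and places a C1 leaving group antiperiplanar to the shared bond.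
The bicycle is cut at C4=C5 (ring-closing metathesis), C5–C6 (vinyl addition) and C1–C10 (Mukaiyama aldol), which leads to (S)-4-silyloxycyclopentenone and an aldehyde made from (R)-glycidol.
Forward order of rings: five-membered ring purchased, seven-membered ring by metathesis, ten-membered ring by cleavage of the fusion bond, lactone ring last.
Stereochemistry: C8 comes from the cyclopentenone and C2 from glycidol. C10 and C1 come from an aldol anti to the C8 silyl ether under chelate control, and this pair fixes the E alkene. The C6 carbinol directs the C4/C5 epoxidation in the rigid bicycle, the epoxide then directs the C6 reduction, and C7 comes from hydride addition to the butenolide on the face of C8–H.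
Germacrane numbering (C1–C15) is used for every intermediate; PMB = 4-methoxybenzyl, TBS = tert-butyldimethylsilyl, TES = triethylsilyl.

Key step: step 13

Step 1
Reactants: 1 (R)-glycidol; 2 isopropenylmagnesium bromide
Product: 3 (S)-4-methylpent-4-ene-1,2-diol
Conditions: CH2=C(CH3)MgBr (2.5 equiv), CuI (10 mol %), THF, −30 → 0 °C; NH4Cl (aq)
Reagents that add atoms: none
Why: Copper-catalysed Grignard opening of the epoxide (SN2 at the unsubstituted carbon after the first equivalent has deprotonated the hydroxyl) leaves the stereocentre, the later C2, untouched.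

Step 2
Reactants: 3 (S)-4-methylpent-4-ene-1,2-diol
Product: 4 (4S)-2-(4-methoxyphenyl)-4-(2-methylprop-2-en-1-yl)-1,3-dioxolane
Conditions: 4-MeOC6H4CH(OMe)2, PPTS (cat.), CH2Cl2, 20 °C
Reagents that add atoms: 4-methoxybenzaldehyde dimethyl acetal, COC(OC)c1ccc(OC)cc1
Why: Acid-catalysed transacetalisation of the 1,2-diol should give the five-membered 4-methoxybenzylidene acetal, the acetal carbon being an inconsequential mixture.

Step 3
Reactants: 4 benzylidene acetal
Product: 5 (S)-2-(4-methoxybenzyloxy)-4-methylpent-4-en-1-ol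
Conditions: i-Bu2AlH (3 equiv), CH2Cl2, −78 → 0 °C
Reagents that add atoms: none
Why: Regioselective reductive opening of the benzylidene acetal, in which aluminium binds the less hindered primary oxygen and hydride reduces the oxocarbenium ion, should leave the PMB group on the secondary oxygen.

Step 4
Reactants: 5 primary alcohol
Product: 6 (S)-2-(4-methoxybenzyloxy)-4-methylpent-4-enal
Conditions: Dess–Martin periodinane, CH2Cl2, 0 → 20 °C; used crude
Reagents that add atoms: none
Why: Dess–Martin oxidation of the primary alcohol under non-basic conditions should not epimerise the α-alkoxy centre, and the aldehyde is used at once.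

Step 5
Reactants: 7 (S)-4-(tert-butyldimethylsilyloxy)cyclopent-2-en-1-one
Product: 8 (S)-4-(tert-butyldimethylsilyloxy)-2-iodocyclopent-2-en-1-one
Conditions: I2, pyridine, CH2Cl2, 0 → 20 °C
Reagents that add atoms: iodine, II
Why: Johnson α-iodination of the enone (conjugate addition of pyridine, iodination of the enolate, elimination) does not involve C8.

Step 6
Reactants: 8 iodoenone
Product: 9 (S)-4-(tert-butyldimethylsilyloxy)-2-methylcyclopent-2-en-1-one
Conditions: Me4Sn, PdCl2(PhCN)2 (5 mol %), AsPh3, CuI, N-methylpyrrolidinone, 80 °C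
Reagents that add atoms: tetramethylstannane, C[Sn](C)(C)C
Why: Stille coupling of the vinyl iodide (oxidative addition to zerovalent palladium, methyl transfer from tin assisted by CuI, reductive elimination) runs under neutral conditions that spare the γ-silyloxy enone.

Step 7
Reactants: 9 methyl enone
Product: 10 (R)-4-(tert-butyldimethylsilyloxy)-2-methyl-1-(triethylsilyloxy)cyclopent-1-ene
Conditions: Et3SiH, RhCl(PPh3)3 (1 mol %), THF, 50 °C
Reagents that add atoms: triethylsilane, CC[SiH](CC)CC
Why: Rhodium-catalysed 1,4-hydrosilylation of the enone should deliver the tetrasubstituted C6=C10 enol silane regiospecifically, without a basic enolate that could expel the C8 silyloxy group.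

Step 8
Reactants: 10 enol silane; 6 aldehyde
Product: 11 (2S,4R)-4-(tert-butyldimethylsilyloxy)-2-[(1S,2S)-1-hydroxy-2-(4-methoxybenzyloxy)-4-methylpent-4-en-1-yl]-2-methylcyclopentan-1-one
Conditions: MgBr2·OEt2 (3 equiv), CH2Cl2, −78 → −20 °C; NaHCO3 (aq)
Reagents that add atoms: none
Why: Chelation-controlled Mukaiyama aldol addition through an open transition state: magnesium bridges the aldehyde and PMB-ether oxygens so that the enol silane adds to C1 on the face of C2–H (1,2-syn, sets C1), and the cyclopentene reacts at C10 on the face opposite the C8 silyl ether (sets the quaternary C10 with its methyl cis to OTBS).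

Step 9
Reactants: 11 aldol adduct; 12 vinylmagnesium bromide
Product: 13 C6 vinyl carbinol (C6 hydroxyl trans to the C10 methyl)
Conditions: CeCl3 (3 equiv), CH2=CHMgBr (3 equiv), THF, −78 °C; NH4Cl (aq)
Reagents that add atoms: none
Why: Organocerium 1,2-addition (low basicity, so no enolisation toward C7) to the ketone while the metal is held by the C1 alkoxide, the PMB ether and the carbonyl oxygen, which places C2 over the face of the five-membered ring that carries the side chain, so vinyl should enter cis to the C10 methyl and the new C6 hydroxyl ends trans to it.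

Step 10
Reactants: 13 vinyl carbinol
Product: 14 trans-fused hydroazulene diol
Conditions: second-generation Grubbs catalyst (5 mol %), CH2Cl2 (5 mM), 40 °C
Reagents that add atoms: none
Why: Ring-closing metathesis of the vinyl and isopropenyl groups should close the seven-membered ring as the trisubstituted C4=C5 alkene, necessarily Z in a cycloheptene, with loss of ethene.

Step 11
Reactants: 14 hydroazulene diol
Product: 15 4,5-epoxy diol (epoxide oxygen cis to the C6 hydroxyl)
Conditions: VO(acac)2 (5 mol %), t-BuOOH (decane), CH2Cl2, 0 → 20 °C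
Reagents that add atoms: tert-butyl hydroperoxide, CC(C)(C)OO
Why: Vanadium-catalysed epoxidation of a cyclic allylic alcohol, in which the tertiary C6 alkoxide bound to vanadium delivers the peroxide oxygen to the alkene face syn to C6–OH, sets C4 and C5.

Step 12
Reactants: 15 epoxy diol
Product: 16 epoxy hydroxy mesylate (C1 methanesulfonate)
Conditions: MsCl, Et3N, CH2Cl2, −20 → 0 °C
Reagents that add atoms: methanesulfonyl chloride, CS(=O)(=O)Cl
Why: Sulfonylation through sulfene is selective for the secondary C1 hydroxyl, the tertiary C6 hydroxyl being too hindered to react.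

Step 13
Reactants: 16 epoxy hydroxy mesylate
Product: 18 (1(10)E,2S,4R,5R,8R)-4,5-epoxy-2-(4-methoxybenzyloxy)-8-(tert-butyldimethylsilyloxy)-4,10-dimethylcyclodec-1(10)-en-6-one, via potassium C6 alkoxide 17 (not isolated)
Conditions: KOt-Bu (1.1 equiv), THF, 0 °C, 30 min; pH 7 buffer
Reagents that add atoms: none
Why: Deprotonation of the tertiary C6 hydroxyl gives alkoxide 17, whose lone pair forms the C6=O bond while the C6–C10 σ electrons become the C10=C1 π bond and mesylate leaves C1 in one concerted step (Grob/Wharton fragmentation of a cyclic 1,3-diol monosulfonate; the closest precedent is the preparation of E-cyclodecenones from decalin-1,3-diol monosulfonates). No ring is closed by bond formation: the ten-membered ring appears by cleavage of the bond shared by the five- and seven-membered rings, so no exo or endo closure mode applies. No stereocentre is created; the new stereo-element is the C1=C10 geometry, which should be E because in the trans-fused chair the equatorial C1–OMs bond is antiperiplanar to C6–C10 and C2 is then anti to C9. Fragmentation has to win over oxetane formation, E2 loss of methanesulfonic acid and Payne-type attack on the epoxide: the rigid trans fusion holds the antiperiplanar array, C2–H is gauche to the mesylate, and the epoxide oxygen is cis to the alkoxide, so backside attack on C5 is not possible. C2, C4, C5 and C8 are not touched.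

Step 14
Reactants: 18 epoxy cyclodecenone
Product: 22 (E)-alkylidene keto ester [C7=C11H–CO2Et], via lithium C6 enolate 19 (not isolated), via lithium aldolate 20 (not isolated), via C11 mesylate 21 (not isolated)
Conditions: LiN(SiMe3)2, THF, −78 °C; ethyl glyoxylate, −78 °C; MsCl, −78 °C; Et3N, −78 → 20 °C
Reagents that add atoms: ethyl glyoxylate, CCOC(=O)C=O
Why: Aldol condensation: the kinetic lithium enolate (only C7 carries removable α-hydrogens) adds to the aldehyde of ethyl glyoxylate, and mesylation of the aldolate followed by E1cB loss of methanesulfonate should give the alkylidene as the E isomer (ester anti to the C6 carbonyl and therefore cis to C8), the transient C7 and C11 centres being cleared.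

Step 15
Reactants: 22 alkylidene keto ester
Product: 23 (6S)-epoxy alcohol ester
Conditions: Zn(BH4)2, Et2O, −20 °C
Reagents that add atoms: none
Why: Chelation-controlled 1,2-reduction of an α,β-epoxy ketone, in which zinc bridges the carbonyl and epoxide oxygens and hydride attacks C6 on the face away from C4, should give the anti (erythro) epoxy alcohol, which is the C6 configuration of the target.

Step 16
Reactants: 23 epoxy alcohol ester
Product: 25 butenolide alcohol [8,12-lactone with C7=C11], via C8 hydroxy ester 24 (not isolated)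
Conditions: Bu4NF, AcOH (1:1), THF, 0 → 40 °C
Reagents that add atoms: none
Why: Buffered fluoride desilylation frees the C8 hydroxyl, which lies cis to the ester across C7=C11 and lactonises (5-exo-trig acyl substitution) to the butenolide, whereas the C6 hydroxyl is trans to the ester and cannot lactonise.

Step 17
Reactants: 25 butenolide alcohol
Product: 26 butenolide C6 triethylsilyl ether
Conditions: Et3SiCl, imidazole, DMF, 0 → 20 °C
Reagents that add atoms: chlorotriethylsilane, CC[Si](Cl)(CC)CC
Why: Silylation of the secondary C6 alcohol masks it for the later enolate step and excludes translactonisation once the lactone is saturated.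

Step 18
Reactants: 26 butenolide silyl ether
Product: 27 cis-fused saturated lactone (H7 cis to H8)
Conditions: Cu(OAc)2·H2O (5 mol %), 1,2-bis(diphenylphosphino)benzene (5 mol %), (EtO)2MeSiH, t-BuOH, toluene, 0 → 20 °C
Reagents that add atoms: none
Why: Copper hydride-catalysed conjugate reduction of the butenolide should add hydride to C7 on the face of C8–H, away from C9 and the ten-membered ring that leave the planar butenolide on the other face, so that H7 ends cis to H8 (sets C7).

Step 19
Reactants: 27 saturated lactone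
Product: 31 α-methylene lactone [C11=C13], via lithium lactone enolate 28 (not isolated), via Mannich base 29 (not isolated), via trimethylammonium iodide 30 (not isolated)
Conditions: LiN(i-Pr)2, THF, −78 °C; Me2N=CH2+ I−, −78 → 0 °C; MeI, MeOH, 20 °C; NaHCO3 (aq), CH2Cl2
Reagents that add atoms: N,N-dimethylmethyleneiminium iodide, C=[N+](C)C.[I-]
Why: α-Methylenation of the lactone by a Mannich reaction of its lithium enolate with the iminium salt, quaternisation and E1cB loss of trimethylamine; only C11 is enolisable and no stereocentre is affected.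

Step 20
Reactants: 31 α-methylene lactone
Product: 32 C2 alcohol
Conditions: DDQ, CH2Cl2/pH 7 buffer, 0 → 20 °C
Reagents that add atoms: none
Why: Oxidative cleavage of the PMB ether by DDQ (hydride abstraction, then hydrolysis of the oxocarbenium ion) under buffered conditions should spare the epoxide, the silyl ether and the α-methylene lactone.

Step 21
Reactants: 32 C2 alcohol
Product: 33 C2,C6 diol
Conditions: Et3N·3HF, THF, 20 °C
Reagents that add atoms: none
Why: Fluoride cleavage of the triethylsilyl ether under nearly neutral conditions avoids acid-induced transannular opening of the epoxide and base-induced translactonisation.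

Step 22
Reactants: 33 diol
Product: 34 CNP0270851.1, (1(10)E,2S,4R,5S,6S,7R,8R)-2,6-diacetoxy-4,5-epoxygermacra-1(10),11(13)-dien-12,8-olide
Conditions: Ac2O, pyridine, DMAP (cat.), CH2Cl2, 0 → 20 °C
Reagents that add atoms: acetic anhydride, CC(=O)OC(C)=O
Why: DMAP-catalysed acylation of both secondary alcohols completes the target without touching a stereocentre.

**Compound list**

1 | (R)-glycidol | OC[C@@H]1CO1 | starting material
2 | isopropenylmagnesium bromide | C=C(C)[Mg]Br | starting material
3 | (S)-4-methylpent-4-ene-1,2-diol | OC[C@@H](O)CC(C)=C | intermediate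
4 | (4S)-2-(4-methoxyphenyl)-4-(2-methylprop-2-en-1-yl)-1,3-dioxolane (both acetal epimers) | C=C(C)C[C@H]1COC(c2ccc(OC)cc2)O1 | intermediate
5 | (S)-2-(4-methoxybenzyloxy)-4-methylpent-4-en-1-ol | OC[C@@H](OCc1ccc(OC)cc1)CC(C)=C | intermediate
6 | (S)-2-(4-methoxybenzyloxy)-4-methylpent-4-enal | O=C[C@@H](OCc1ccc(OC)cc1)CC(C)=C | intermediate
7 | (S)-4-(tert-butyldimethylsilyloxy)cyclopent-2-en-1-one | O=C1C=C[C@@H](O[Si](C)(C)C(C)(C)C)C1 | starting material
8 | (S)-4-(tert-butyldimethylsilyloxy)-2-iodocyclopent-2-en-1-one | O=C1C(I)=C[C@@H](O[Si](C)(C)C(C)(C)C)C1 | intermediate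
9 | (S)-4-(tert-butyldimethylsilyloxy)-2-methylcyclopent-2-en-1-one | O=C1C(C)=C[C@@H](O[Si](C)(C)C(C)(C)C)C1 | intermediate
10 | (R)-4-(tert-butyldimethylsilyloxy)-2-methyl-1-(triethylsilyloxy)cyclopent-1-ene | CC[Si](CC)(CC)OC1=C(C)C[C@@H](O[Si](C)(C)C(C)(C)C)C1 | intermediate
11 | (2S,4R)-4-(tert-butyldimethylsilyloxy)-2-[(1S,2S)-1-hydroxy-2-(4-methoxybenzyloxy)-4-methylpent-4-en-1-yl]-2-methylcyclopentan-1-one (C10 methyl cis to C8 OTBS; C1 OH and C2 OPMB syn) | C[C@]1(C[C@@H](O[Si](C)(C)C(C)(C)C)CC1=O)[C@H](O)[C@@H](OCc1ccc(OC)cc1)CC(C)=C | intermediate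
12 | vinylmagnesium bromide | C=C[Mg]Br | starting material
13 | C6 vinyl carbinol of 11 (1-vinylcyclopentan-1-ol; C6 OH trans to the C10 methyl and cis to the C1 side chain) | C[C@]1(C[C@@H](O[Si](C)(C)C(C)(C)C)C[C@@]1(O)C=C)[C@H](O)[C@@H](OCc1ccc(OC)cc1)CC(C)=C | intermediate
14 | trans-fused hydroazulene diol: bicyclo[5.3.0]dec-4-ene with C6 OH and C10 CH3 at the ring fusion (trans), C1 OH cis to the C10 methyl, C2 OPMB trans to C1 OH, C8 OTBS cis to the C10 methyl, CH3 on C4 | C[C@@]12C[C@@H](O[Si](C)(C)C(C)(C)C)C[C@@]1(O)C=C(C)C[C@H](OCc3ccc(OC)cc3)[C@H]2O | intermediate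
15 | 4,5-epoxide of 14, epoxide oxygen cis to the C6 OH | C[C@@]12C[C@@H](O[Si](C)(C)C(C)(C)C)C[C@@]1(O)[C@@H]3O[C@]3(C)C[C@H](OCc4ccc(OC)cc4)[C@H]2O | intermediate
16 | C1 methanesulfonate of 15 (fragmentation precursor) | C[C@@]12C[C@@H](O[Si](C)(C)C(C)(C)C)C[C@@]1(O)[C@@H]3O[C@]3(C)C[C@H](OCc4ccc(OC)cc4)[C@H]2OS(C)(=O)=O | intermediate
17 | potassium C6 alkoxide of 16 | C[C@@]12C[C@@H](O[Si](C)(C)C(C)(C)C)C[C@@]1([O-])[C@@H]3O[C@]3(C)C[C@H](OCc4ccc(OC)cc4)[C@H]2OS(C)(=O)=O.[K+] | intermediate (not isolated)
18 | (1(10)E,2S,4R,5R,8R)-4,5-epoxy-2-(4-methoxybenzyloxy)-8-(tert-butyldimethylsilyloxy)-4,10-dimethylcyclodec-1(10)-en-6-one (cis-epoxide, germacrane ring numbering) | C1C(=O)[C@@H]2O[C@]2(C)C[C@H](OCc3ccc(OC)cc3)/C=C(C)/C[C@H]1O[Si](C)(C)C(C)(C)C | intermediate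
19 | lithium C6(O)=C7 enolate of 18 | C1=C(O[Li])[C@@H]2O[C@]2(C)C[C@H](OCc3ccc(OC)cc3)/C=C(C)/C[C@H]1O[Si](C)(C)C(C)(C)C | intermediate (not isolated)
20 | lithium aldolate: 18 carrying CH(OLi)CO2Et on C7 (mixture at C7 and C11) | C1(C(O[Li])C(=O)OCC)C(=O)[C@@H]2O[C@]2(C)C[C@H](OCc3ccc(OC)cc3)/C=C(C)/C[C@H]1O[Si](C)(C)C(C)(C)C | intermediate (not isolated)
21 | C11 methanesulfonate of the aldol adduct (mixture at C7 and C11) | C1(C(OS(C)(=O)=O)C(=O)OCC)C(=O)[C@@H]2O[C@]2(C)C[C@H](OCc3ccc(OC)cc3)/C=C(C)/C[C@H]1O[Si](C)(C)C(C)(C)C | intermediate (not isolated)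
22 | ethyl (E)-2-(6-oxocyclodecenylidene)acetate: 18 with C7=C11H–CO2Et, ester cis to C8 | CCOC(=O)/C=C1/C(=O)[C@@H]2O[C@]2(C)C[C@H](OCc3ccc(OC)cc3)/C=C(C)/C[C@H]1O[Si](C)(C)C(C)(C)C | intermediate
23 | (6S)-alcohol of 22 (C6 OH anti to the epoxide, erythro) | CCOC(=O)/C=C1/[C@H](O)[C@@H]2O[C@]2(C)C[C@H](OCc3ccc(OC)cc3)/C=C(C)/C[C@H]1O[Si](C)(C)C(C)(C)C | intermediate
24 | C8 hydroxy ester (23 without the TBS group) | CCOC(=O)/C=C1/[C@H](O)[C@@H]2O[C@]2(C)C[C@H](OCc3ccc(OC)cc3)/C=C(C)/C[C@H]1O | intermediate (not isolated)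
25 | butenolide alcohol: 8,12-lactone with C7=C11, free C6 OH, 4,5-epoxide, C2 OPMB, E C1=C10 | O=C1C=C2[C@H](O)[C@@H]3O[C@]3(C)C[C@H](OCc4ccc(OC)cc4)/C=C(C)/C[C@H]2O1 | intermediate
26 | C6 triethylsilyl ether of 25 | O=C1C=C2[C@H](O[Si](CC)(CC)CC)[C@@H]3O[C@]3(C)C[C@H](OCc4ccc(OC)cc4)/C=C(C)/C[C@H]2O1 | intermediate
27 | cis-fused 8,12-lactone (7R,8R; H7 cis to H8), C6 OTES, C2 OPMB | O=C1C[C@H]2[C@H](O[Si](CC)(CC)CC)[C@@H]3O[C@]3(C)C[C@H](OCc4ccc(OC)cc4)/C=C(C)/C[C@H]2O1 | intermediate
28 | lithium enolate of lactone 27 | [Li]OC1=C[C@H]2[C@H](O[Si](CC)(CC)CC)[C@@H]3O[C@]3(C)C[C@H](OCc4ccc(OC)cc4)/C=C(C)/C[C@H]2O1 | intermediate (not isolated)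
29 | C11 (dimethylaminomethyl) lactone (C11 epimers) | O=C1C(CN(C)C)[C@H]2[C@H](O[Si](CC)(CC)CC)[C@@H]3O[C@]3(C)C[C@H](OCc4ccc(OC)cc4)/C=C(C)/C[C@H]2O1 | intermediate (not isolated)
30 | C11 (trimethylammoniomethyl) lactone iodide | O=C1C(C[N+](C)(C)C)[C@H]2[C@H](O[Si](CC)(CC)CC)[C@@H]3O[C@]3(C)C[C@H](OCc4ccc(OC)cc4)/C=C(C)/C[C@H]2O1.[I-] | intermediate (not isolated)
31 | α-methylene lactone (C11=C13), C6 OTES, C2 OPMB | O=C1C(=C)[C@H]2[C@H](O[Si](CC)(CC)CC)[C@@H]3O[C@]3(C)C[C@H](OCc4ccc(OC)cc4)/C=C(C)/C[C@H]2O1 | intermediate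
32 | C2 alcohol, C6 OTES α-methylene lactone | O=C1C(=C)[C@H]2[C@H](O[Si](CC)(CC)CC)[C@@H]3O[C@]3(C)C[C@H](O)/C=C(C)/C[C@H]2O1 | intermediate
33 | C2,C6 diol α-methylene lactone | O=C1C(=C)[C@H]2[C@H](O)[C@@H]3O[C@]3(C)C[C@H](O)/C=C(C)/C[C@H]2O1 | intermediate
34 | CNP0270851.1, (1(10)E,2S,4R,5S,6S,7R,8R)-2,6-diacetoxy-4,5-epoxygermacra-1(10),11(13)-dien-12,8-olide | O=C1C(=C)[C@H]2[C@H](OC(C)=O)[C@@H]3O[C@]3(C)C[C@H](OC(C)=O)/C=C(C)/C[C@H]2O1 | target

**Step count and risks**

Total step count: 22. Longest linear sequence: 19 steps (from (R)-glycidol: steps 1–4 and 8–22).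

Steps most likely to fail:

Step 9. The risk is poor facial selectivity of the vinyl addition. Attack on the face of the C1 side chain would give the C6 epimer, whose hydroxyl would steer the later epoxidation to the wrong face. Retro-aldol cleavage of the C1 alkoxide is a second risk. The fallback sets out from 11 and uses the fact that C6 becomes trigonal in the fragmentation. The same organocerium addition is accepted as the C6-epimeric vinyl carbinol F1, and metathesis then gives the cis-fused hydroazulene diol F2. The epoxide is installed by reagent control instead of hydroxyl direction: a Shi epoxidation (the enantiomer of the fructose-derived ketone matched to the face anti to the C6 hydroxyl, KHSO5, K2CO3 buffer) should give the epoxy diol F3 with C4 and C5 as in 15. Mesylation gives the epoxy mesylate F4, and KOt-Bu fragmentation, expected to outrun Payne equilibration of the trans epoxy alkoxide, comes back to the route at 18.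

Step 13. The risk is diversion of the C6 alkoxide or of tert-butoxide into the neighbouring epoxide (opening or rearrangement) before the C6–C10 bond breaks. The fallback sets out from 14 and fragments at the alkene oxidation level. Mesylation of the C1 hydroxyl gives the ene hydroxy mesylate F5, and KOt-Bu should give the (4Z,1(10)E)-cyclodecadienone F6. Nucleophilic epoxidation of the Z-enone (t-BuOOH, KH, THF, −20 °C) from the peripheral face then returns to the route at 18; the facial sense of this last reaction rests on macrocyclic control and would have to be confirmed.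

Step 14. The risk is loss of the C8 silyloxy group by E1cB elimination from the lithium enolate before it is trapped, together with incomplete E selectivity. The fallback sets out from 18 and avoids a basic enolate. Soft enolisation (Me3SiOTf, Et3N, CH2Cl2, −78 °C) gives the C6=C7 trimethylsilyl enol ether F7. A Mukaiyama aldol addition to ethyl glyoxylate promoted by MgBr2·OEt2 gives the α-hydroxy ester F8. Mesylation and elimination with MsCl and Et3N (through 21) come back to the route at 22.

**Further compounds**

F1 | step 9 | C6 epimer of vinyl carbinol 13 (C6 OH cis to the C10 methyl) | C[C@]1(C[C@@H](O[Si](C)(C)C(C)(C)C)C[C@]1(O)C=C)[C@H](O)[C@@H](OCc1ccc(OC)cc1)CC(C)=C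
F2 | step 9 | cis-fused hydroazulene diol (C6 epimer of 14) | C[C@@]12C[C@@H](O[Si](C)(C)C(C)(C)C)C[C@]1(O)C=C(C)C[C@H](OCc3ccc(OC)cc3)[C@H]2O
F3 | step 9 | 4,5-epoxide of F2 with C4 and C5 as in 15 (epoxide oxygen trans to the C6 OH) | C[C@@]12C[C@@H](O[Si](C)(C)C(C)(C)C)C[C@]1(O)[C@@H]3O[C@]3(C)C[C@H](OCc4ccc(OC)cc4)[C@H]2O
F4 | step 9 | C1 methanesulfonate of F3 | C[C@@]12C[C@@H](O[Si](C)(C)C(C)(C)C)C[C@]1(O)[C@@H]3O[C@]3(C)C[C@H](OCc4ccc(OC)cc4)[C@H]2OS(C)(=O)=O
F5 | step 13 | C1 methanesulfonate of hydroazulene diol 14 (alkene retained) | C[C@@]12C[C@@H](O[Si](C)(C)C(C)(C)C)C[C@@]1(O)C=C(C)C[C@H](OCc3ccc(OC)cc3)[C@H]2OS(C)(=O)=O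
F6 | step 13 | (2Z,6E)-3,7-dimethyl-5-(4-methoxybenzyloxy)-9-(tert-butyldimethylsilyloxy)cyclodeca-2,6-dien-1-one | C1C(=O)/C=C(C)\C[C@H](OCc2ccc(OC)cc2)/C=C(C)/C[C@H]1O[Si](C)(C)C(C)(C)C
F7 | step 14 | C6=C7 trimethylsilyl enol ether of 18 | C1=C(O[Si](C)(C)C)[C@@H]2O[C@]2(C)C[C@H](OCc3ccc(OC)cc3)/C=C(C)/C[C@H]1O[Si](C)(C)C(C)(C)C
F8 | step 14 | α-hydroxy ester: 18 carrying CH(OH)CO2Et on C7 (mixture at C7 and C11) | C1(C(O)C(=O)OCC)C(=O)[C@@H]2O[C@]2(C)C[C@H](OCc3ccc(OC)cc3)/C=C(C)/C[C@H]1O[Si](C)(C)C(C)(C)C
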